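**Strategy**

Everything rests on opening ring A, the phloroglucinol of the chromanone, between C4a and C8a: its carbons C4a, C5, C6, C7, C8 and C8a are the 1,3,5-tricarbonyl tail of a 3-phenylglutaric acid lengthened by two acetate units, and the stereocentre C4 sits β to C2, C5 and C8a, out of reach of enolisation. One base-then-acid operation should therefore fold an open-chain 5,7-dioxo ester into the arene by Claisen closure (C4a–C8a) and tie the acid arm to an ortho phenol (O1–C2). The precursor is a linear (R)-keto ester acid with one free carboxyl group and the C3 stereocentre already in place; C8 benzoylation and C6 prenylation finish the target.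

Key step: step 4

Remark on the chemistry: the cinchona catalyst in step 1 is assumed to deliver the (R)-hemiester 3; should its sense of induction prove opposite, the pseudoenantiomeric catalyst (DHQD)2AQN is used instead. Chain atoms of 7 and 8 are numbered from the benzyl ester or acid carbon as C1. The target is (R) at C4.

**Route**

Step 1
Reactants: 1 3-phenylglutaric anhydride; 2 benzyl alcohol
Product: 3 (R)-5-(benzyloxy)-5-oxo-3-phenylpentanoic acid
Conditions: BnOH (2 equiv), (DHQ)2AQN [hydroquinine (anthraquinone-1,4-diyl) diether, 0.2 equiv], Et2O, −40 °C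
Reagents that add atoms: none
Why: Cinchona-alkaloid-catalysed alcoholytic desymmetrisation of a prochiral cyclic anhydride, in which the quinuclidine nitrogen acts as general base for benzyl alcohol inside the chiral pocket and so distinguishes the two enantiotopic carbonyl groups, setting C3 by catalyst control.

Step 2
Reactants: 3 (R)-5-(benzyloxy)-5-oxo-3-phenylpentanoic acid; 4 methyl acetoacetate
Product: 7 1-benzyl 9-methyl (R)-5,7-dioxo-3-phenylnonanedioate, via acyl imidazolide 5 (not isolated), via acetoacetate dianion 6 (not isolated)
Conditions: 3, CDI (1.1 equiv), THF, rt; separately 4 (3 equiv), NaH then n-BuLi, THF, 0 °C; combine at −78 °C, warm to −20 °C; cold 1 M HCl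
Reagents that add atoms: none
Why: γ-Acylation of a β-keto ester dianion by an N-acylimidazole (Claisen-type chain extension), in which the imidazolide is far more electrophilic than the benzyl ester at low temperature, excess dianion absorbs the acidic protons of the product, and the stereocentre, β to both carbonyls, is untouched.

Step 3
Reactants: 7 1-benzyl 9-methyl (R)-5,7-dioxo-3-phenylnonanedioate
Product: 8 (R)-9-methoxy-5,7,9-trioxo-3-phenylnonanoic acid
Conditions: H2 (1 atm), 10% Pd/C, EtOAc, rt
Reagents that add atoms: none
Why: Catalytic hydrogenolysis cleaves only the O–benzyl bond, since the aliphatic ketones, the methyl ester and the C–phenyl stereocentre are inert to H2 over Pd/C at ambient pressure.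

Step 4
Reactants: 8 (R)-9-methoxy-5,7,9-trioxo-3-phenylnonanoic acid
Product: 10 (R)-5,7-dihydroxy-4-phenylchroman-2-one, via trihydroxyphenyl acid 9 (not isolated)
Conditions: Mg(OMe)2 (8 equiv), degassed MeOH, reflux, Ar; then 2 M HCl to pH 1, 40 °C
Reagents that add atoms: none
Why: Proposed new method: Mg(OMe)2 turns 8 into a magnesium carboxylate and a chelated 1,3-diketonate, and reversible deprotonation at C4, the methylene between the stereocentre C3 and the C5 ketone, gives a carbanion that adds to the C9 ester carbonyl in a 6-(enolendo)-exo-trig Claisen closure (C4–C9, the later C4a–C8a bond); loss of methoxide leaves a 2-substituted cyclohexane-1,3,5-trione that tautomerises irreversibly to the phloroglucinol ring A of 9. The closest known reaction types are the Mg(OMe)2- or alkoxide-mediated Claisen aromatisation of 3,5,7-trioxo esters to acylphloroglucinols and the Dieckmann-type closure of 5-oxo esters to cyclohexane-1,3-diones; what is new is that the attacking carbon of a 3,5-dioxo ester is activated by a single ketone. On acidification the propanoic acid arm of 9 esterifies an ortho phenol in a 6-exo-trig lactonisation (O1–C2), and since the two ortho hydroxyls are equivalent by the local symmetry of ring A only one lactone can result. No stereocentre is formed, and the existing one (C3 of 8, C4 of 10) is β to every carbonyl and carries no leaving group, so neither enolisation nor elimination can erode it. The selectivity needed is C-acylation through C4: the C1 carboxylate is no electrophile, which shuts off the Dieckmann closure of C6 onto C1, every other C–C closure would give a four-membered ring, and O-acylation to the 4-hydroxy-2-pyranone is reopened by methoxide on the chelating magnesium whereas aromatisation is not reversed.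

Step 5
Reactants: 10 (R)-5,7-dihydroxy-4-phenylchroman-2-one; 11 benzoyl chloride
Product: 12 (R)-8-benzoyl-5,7-dihydroxy-4-phenylchroman-2-one
Conditions: BzCl (1.1 equiv), AlCl3 (3.5 equiv), PhNO2, 0 °C to 50 °C; ice/1 M HCl
Reagents that add atoms: none
Why: Friedel–Crafts acylation (any O-benzoate formed first is carried on to carbon by Fries rearrangement under AlCl3) should go to C8, the resorcinol-type position ortho to 7-OH and para to 5-OH, because C6 lies buried between two aluminium phenoxides and the aluminium chelate of the product ketone with O7 deactivates the ring against a second acylation, while the lactone and the non-enolisable C4 centre are not engaged at or below 50 °C.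

Step 6
Reactants: 12 (R)-8-benzoyl-5,7-dihydroxy-4-phenylchroman-2-one; 13 2-methylbut-3-en-2-ol
Product: 14 (R)-8-benzoyl-5,7-dihydroxy-6-(3-methylbut-2-en-1-yl)-4-phenylchroman-2-one (target)
Conditions: 2-methylbut-3-en-2-ol (1.5 equiv), BF3·OEt2 (0.5 equiv), dioxane, rt; stopped at partial conversion, 12 recovered
Reagents that add atoms: none
Why: Lewis-acid Friedel–Crafts prenylation with the 1,1-dimethylallyl cation from the tertiary alcohol should attack C6, the only unsubstituted ring carbon and one activated by both flanking hydroxyls, through its unhindered primary terminus to give the linear prenyl group, and the non-basic, non-aqueous medium keeps the lactone closed so that the O1/O5 assignment cannot scramble.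

**Compound list**

1 | 3-phenylglutaric anhydride (4-phenyloxane-2,6-dione) | O=C1CC(c2ccccc2)CC(=O)O1 | starting material
2 | benzyl alcohol | OCc1ccccc1 | starting material
3 | (R)-5-(benzyloxy)-5-oxo-3-phenylpentanoic acid | OC(=O)C[C@H](CC(=O)OCc1ccccc1)c1ccccc1 | intermediate
4 | methyl acetoacetate | COC(=O)CC(C)=O | starting material
5 | benzyl (R)-5-(imidazol-1-yl)-5-oxo-3-phenylpentanoate | O=C(C[C@H](CC(=O)OCc1ccccc1)c1ccccc1)n1ccnc1 | intermediate (not isolated)
6 | sodium lithium dianion of methyl acetoacetate | COC(=O)[CH-]C(=O)[CH2-].[Na+].[Li+] | intermediate (not isolated)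
7 | 1-benzyl 9-methyl (R)-5,7-dioxo-3-phenylnonanedioate | O=C(OCc1ccccc1)C[C@@H](CC(=O)CC(=O)CC(=O)OC)c1ccccc1 | intermediate
8 | (R)-9-methoxy-5,7,9-trioxo-3-phenylnonanoic acid | OC(=O)C[C@@H](CC(=O)CC(=O)CC(=O)OC)c1ccccc1 | intermediate (key-step precursor)
9 | (R)-3-phenyl-3-(2,4,6-trihydroxyphenyl)propanoic acid | OC(=O)C[C@@H](c1c(O)cc(O)cc1O)c1ccccc1 | intermediate (not isolated)
10 | (R)-5,7-dihydroxy-4-phenylchroman-2-one | Oc1cc(O)c2c(c1)OC(=O)C[C@@H]2c1ccccc1 | intermediate (key-step product)
11 | benzoyl chloride | O=C(Cl)c1ccccc1 | starting material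
12 | (R)-8-benzoyl-5,7-dihydroxy-4-phenylchroman-2-one | O=C(c1ccccc1)c1c(O)cc(O)c2c1OC(=O)C[C@@H]2c1ccccc1 | intermediate
13 | 2-methylbut-3-en-2-ol | CC(C)(O)C=C | starting material
14 | (R)-8-benzoyl-5,7-dihydroxy-6-(3-methylbut-2-en-1-yl)-4-phenylchroman-2-one | CC(C)=CCc1c(O)c(C(=O)c2ccccc2)c2c(c1O)[C@@H](c1ccccc1)CC(=O)O2 | target

**Step count and risks**

Total step count: 6. Longest linear sequence: 6 steps (1 → 3 → 7 → 8 → 10 → 12 → 14).

Steps most likely to fail:

1. Step 4 (the step labelled as a proposed new method). Deprotonation at C4 may never compete, so that the chain is drained by O-acylation into a pyranone that does not reopen, by retro-Claisen cleavage of the 1,3-diketone by methoxide, or by intermolecular condensation. The fallback uses known chemistry only. It uses none of compounds 1–9, so it sets out not from a numbered compound but from commercial 2,4,6-trimethoxybenzaldehyde F1, and it comes back to the route at compound 10. Horner–Wadsworth–Emmons olefination of F1 with trimethyl phosphonoacetate (NaH, THF) should give methyl (E)-3-(2,4,6-trimethoxyphenyl)acrylate F2. Rhodium-catalysed asymmetric 1,4-addition of phenylboronic acid (Rh(acac)(C2H4)2, the BINAP enantiomer that gives the R product, dioxane/H2O, 100 °C) should give methyl (R)-3-phenyl-3-(2,4,6-trimethoxyphenyl)propanoate F3. BBr3 (CH2Cl2, −78 °C to rt) followed by aqueous acid should remove the three O-methyl groups and close the lactone to 10.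

2. Step 6. The acid may cyclise the new prenyl group onto 5-OH or 7-OH to a chroman, the allyl cation may oligomerise, or the deactivated ring may convert poorly. The fallback sets out from compound 12 and comes back at compound 14. Copper-catalysed O-alkylation of the unchelated 5-OH with 2-methylbut-3-yn-2-yl trifluoroacetate (DBU, CuCl2 cat., MeCN, 0 °C) should give (R)-8-benzoyl-7-hydroxy-5-[(2-methylbut-3-yn-2-yl)oxy]-4-phenylchroman-2-one F4; the 7-OH is held back by its hydrogen bond to the benzoyl group. Semihydrogenation (H2, Pd/CaCO3 poisoned with Pb(OAc)2, quinoline, EtOAc) should give (R)-8-benzoyl-7-hydroxy-5-[(2-methylbut-3-en-2-yl)oxy]-4-phenylchroman-2-one F5. Heating (toluene, 110 °C) should trigger the aromatic Claisen rearrangement, whose only open ortho terminus is C6, and deliver 14 under neutral conditions.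

3. Step 5. Attack may compete at C6 or occur twice, acyl transfer may stop at oxygen, or the Lewis acid may open the aryl lactone. The fallback sets out from compound 10 and comes back at compound 12. Silylation (TIPSCl, imidazole, DMF) should give (R)-4-phenyl-5,7-bis[(triisopropylsilyl)oxy]chroman-2-one F6, in which C6 is shielded by two bulky silyl ethers. Iodination (NIS, MeCN, 0 °C) should then go to C8 and give (R)-8-iodo-4-phenyl-5,7-bis[(triisopropylsilyl)oxy]chroman-2-one F7. Carbonylative Stille coupling (PhSnBu3, CO 1 atm, Pd(PPh3)4, toluene, 90 °C) should give (R)-8-benzoyl-4-phenyl-5,7-bis[(triisopropylsilyl)oxy]chroman-2-one F8. Desilylation (HF·pyridine, THF, 0 °C) should release 12 without opening the lactone.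

**Further compounds**

F1 | step 4 | 2,4,6-trimethoxybenzaldehyde (commercial) | COc1cc(OC)c(C=O)c(OC)c1
F2 | step 4 | methyl (E)-3-(2,4,6-trimethoxyphenyl)acrylate | COC(=O)/C=C/c1c(OC)cc(OC)cc1OC
F3 | step 4 | methyl (R)-3-phenyl-3-(2,4,6-trimethoxyphenyl)propanoate | COC(=O)C[C@@H](c1c(OC)cc(OC)cc1OC)c1ccccc1
F4 | step 6 | (R)-8-benzoyl-7-hydroxy-5-[(2-methylbut-3-yn-2-yl)oxy]-4-phenylchroman-2-one | C#CC(C)(C)Oc1cc(O)c(C(=O)c2ccccc2)c2c1[C@@H](c1ccccc1)CC(=O)O2
F5 | step 6 | (R)-8-benzoyl-7-hydroxy-5-[(2-methylbut-3-en-2-yl)oxy]-4-phenylchroman-2-one | C=CC(C)(C)Oc1cc(O)c(C(=O)c2ccccc2)c2c1[C@@H](c1ccccc1)CC(=O)O2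
F6 | step 5 | (R)-4-phenyl-5,7-bis[(triisopropylsilyl)oxy]chroman-2-one | CC(C)[Si](C(C)C)(C(C)C)Oc1cc(O[Si](C(C)C)(C(C)C)C(C)C)c2c(c1)OC(=O)C[C@@H]2c1ccccc1
F7 | step 5 | (R)-8-iodo-4-phenyl-5,7-bis[(triisopropylsilyl)oxy]chroman-2-one | Ic1c(O[Si](C(C)C)(C(C)C)C(C)C)cc(O[Si](C(C)C)(C(C)C)C(C)C)c2c1OC(=O)C[C@@H]2c1ccccc1
F8 | step 5 | (R)-8-benzoyl-4-phenyl-5,7-bis[(triisopropylsilyl)oxy]chroman-2-one | O=C(c1ccccc1)c1c(O[Si](C(C)C)(C(C)C)C(C)C)cc(O[Si](C(C)C)(C(C)C)C(C)C)c2c1OC(=O)C[C@@H]2c1ccccc1
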